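## Structural features

The target is a diarylheptanoid in which five chain carbons and one oxygen form a tetrahydropyran: O1, C2 bearing ring A (3,4-dihydroxy-5-methoxyphenyl), C3, the C4 carbinol, C5, and C6 bearing a two-carbon arm that ends in ring B (4-hydroxyphenyl). The three stereocentres are C2 (S), C4 (R) and C6 (S); none is adjacent to another, C2 and C6 flank the ring oxygen, and all three substituents are cis, so they sit equatorial on one chair. The fragile parts are the catechol of ring A (oxidised in air, especially under base), the third phenol, and the C2–O1 bond, a benzylic ether that can ionise under acid and can be cleaved by hydrogenolysis. The 4-oxygen of ring A is flanked by two ortho oxygens and should be twisted out of conjugation, so C2 should be less prone to ionise than a 4-alkoxybenzyl ether, though it stays sensitive while it is also allylic. The real difficulty is the absolute configuration together with the cis relation of C2 and C6 across O1; C4 should then follow from the chair. The key step exploits the C3–C4 edge of the ring, which carries only hydrogen and the C4 oxygen: once C2 and C6 are linked through O1, a vinyl group on C2 and an allyl group on C6 can be closed to a C3=C4 alkene by metathesis without touching either ether stereocentre. That alkene is unsymmetrical, C3 being next to the allylic ether carbon C2, which gives a handle for returning the oxygen to C4.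

## Logic of the disconnections

**19 back to 18.** The three phenolic O–H bonds are retraced to O–CH2Ph bonds. Free phenols and a catechol would quench the alkoxide chemistry and would not survive the copper, iridium, ruthenium and palladium steps; one kind of ether allows a single neutral operation at the end. The gain is a robust intermediate whose only acidic proton is the C4 hydroxyl. The demand is that hydrogenolysis removes three aryl benzyl ethers and spares the benzylic C2–O1 ring bond.

**18 back to 17.** The C4–H bond is cut, turning the carbinol into a ketone. The equatorial alcohol is the expected product of small-hydride addition to a chair with the C2 and C6 substituents equatorial, so C4 need not be carried as a stereocentre. The gain is one stereocentre fewer. The demand is axial hydride delivery without ring opening by retro-oxa-Michael reaction.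

**17 back to 16.** The C4=O bond is replaced by a C3=C4 double bond. An alkene is the natural outcome of a ring-closing reaction, and its two carbons are differentiated by the allylic C2–O1 bond. The gain is that no earlier intermediate carries oxygen at C4. The demand is an oxidation that places oxygen on C4 and not on C3, under conditions the C2–O1 bond tolerates.

**16 back to 15.** The C3=C4 bond is cut, each end gaining a CH2 terminus. This is the only ring edge free of stereocentres, and cutting it opens the ring into a bis-secondary ether with two monosubstituted alkenes. The gain is that the ring problem becomes an acyclic ether problem. The demand is a closure faster than dimerisation and alkene migration, leaving C2 and C6 untouched.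

**15 back to 6 and 12, through 13 and 14.** The C2–O1 bond is cut. It is an allylic and benzylic C–O bond, the type formed branch-selectively by iridium allyl chemistry from a linear cinnamyl electrophile, while the oxygen and the C6 centre stay with the alcohol. The gain is two fragments of similar size, one with a single stereocentre and one with none. The demand is a catalyst that gives the branched ether and sets C2 as (S) irrespective of the existing C6 centre, a soft alkoxide, and a leaving group that releases no competing nucleophile.

**12 back to 11, 10, 8 with 9, and 7.** The carbonate C–O bond, the allylic alcohol oxidation level, the cinnamyl C=C bond and the two benzyl ether bonds are cut in turn. Each is a standard functional-group operation on an aromatic aldehyde. The gain is arrival at a commercial benzaldehyde and a commercial phosphonate. The demand is clean E geometry in the olefination and 1,2-reduction of the enoate.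

**6 back to 3 and 4, through 5, then to 2 and 1.** The bond between the carbinol carbon and the allyl CH2 is cut. Allyl addition to an aldehyde is the shortest way to the homoallylic carbinol and also supplies the alkene needed for the metathesis. The gain is an achiral aldehyde, reached by oxidation and phenol protection of a commercial phenolic alcohol. The demand is enantiofacial control on an unbranched aliphatic aldehyde.

## Other disconnections considered

**Alternative 1:** The cut runs through C3–C4 and C4–C5 of the pyran, with C4 masked as a dithiane carbon; the ring C–O bond is left for later.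

- **Forward step.** Lithiated 2-(tert-butyldimethylsilyl)-1,3-dithiane A4 would open (S)-2-{2-[4-(benzyloxy)phenyl]ethyl}oxirane A2 at its CH2. HMPA would then trigger a 1,4-Brook shift of silicon to the new alkoxide, and the regenerated dithiane anion would open (R)-2-[3,4-bis(benzyloxy)-5-methoxyphenyl]oxirane A3 at its CH2. The product would be the open-chain dithioketal A1.
- **In favour.** Three components are joined in one flask, both carbinol centres come from epoxides of defined configuration, and the C4 oxidation level is fixed with no regiochemical question. On this last point it is better than the chosen plan, whose Wacker step must discriminate C4 from C3; it is also at least the equal in convergence.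
- **Against.** A1 is acyclic. As drawn, both of its carbinol carbons already have the configuration of the target, so an SN2 ring closure at either one would invert it and give the 2,6-trans ring. A workable closure would be dithiane hydrolysis, then acid-induced loss of the benzylic hydroxyl and oxa-Michael re-addition, which would arrive at ketone 17 but discard the centre for which enantiopure A3 was made. The aryl oxirane might also open in part at its benzylic carbon, and sulfur removal must be done beside electron-rich arenes.
- **Comparison.** On structure the chosen plan forms the ring and sets C2 under catalyst control, where this plan defers both. On mechanism both rely on well-behaved ionic steps. On step economy the two epoxides, the linchpin step, hydrolysis, cyclisation, reduction and deprotection would come to about the same count or slightly more.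

**Alternative 2:** The cut is C2–C3 of the pyran, retraced to a temporary acetal.

- **Forward step.** (3S)-5-[4-(Benzyloxy)phenyl]-3-hydroxypentanoic acid A5 would be condensed with aldehyde 8 to the cis-dioxanone A6 and methylenated with Cp2TiMe2 to the enol acetal A7. Me2AlCl would then break the acetal C–O bond to the enol oxygen, and the aluminium enolate would recombine with the aryl-stabilised oxocarbenium ion at carbon to give ketone A8, which is identical with 17.
- **In favour.** The C4 carbonyl is built in, and the 2,6-cis relation comes from substrate control (thermodynamic acetal formation, chair-like recombination) with no chiral catalyst for C2. On both points it is the equal or the better of the chosen plan.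
- **Against.** The oxocarbenium ion bearing ring A is strongly stabilised, which invites loss of the aldehyde or scrambling at the acetal stage. Stoichiometric titanium and aluminium reagents are needed. The sequence is linear from A5, so an error in its enantiopurity is not corrected later.
- **Comparison.** On step economy it would need about the same number of operations as the chosen plan. The chosen plan is more convergent, and it has the advantage that a wrong enantiomer of 6 becomes a separable diastereomer at 15.

**Alternative 3:** The cut is C5–C6.

- **Forward step.** Bu3SnH and AIBN would convert the primary iodide of the E β-alkoxy enone A9 into a radical that adds 6-exo to the enone β-carbon, giving the all-cis pyran A10.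
- **In favour.** C2 and C4 are already in place, the C4 oxygen is present as a silyl ether, and the chair-like transition state of such cyclisations reliably gives the 2,6-cis ring. On C4, which needs neither a Wacker step nor a ketone reduction, it is better than the chosen plan.
- **Against.** The acceptor leaves a carbonyl on the carbon next to ring B, which must be removed later under conditions that also threaten the benzylic C2–O1 bond. A9 requires a differentiated anti-1,3-diol, a primary iodide and a β-alkoxy enone made from a hindered benzylic alcohol. Tin residues must be removed from a polar product.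
- **Comparison.** On structure it corrects the oxidation pattern late, where the chosen plan never misplaces it. On mechanism a radical closure is as dependable as the metathesis. On step economy it would be clearly longer, by an estimated two to three operations.

Key step: step 9

Assumption: the facial senses of the two chiral catalysts ((R)-TRIP acid giving Re-face allylation of 3; the (Sa,Sc,Sc) phosphoramidite giving the (S)-configured branched ether) follow the accepted models for these catalyst families; should either prove opposite, the mirror-image catalyst would be used with no other change.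

## Route

Step 1
Reactants: 1 3-(4-hydroxyphenyl)propan-1-ol
Product: 2 3-[4-(benzyloxy)phenyl]propan-1-ol
Conditions: BnBr (1.05 equiv), K2CO3, acetone, reflux
Reagents that add atoms: benzyl bromide, BrCc1ccccc1
Why: Williamson ether synthesis; K2CO3 deprotonates only the phenol, so the primary alcohol should stay free.

Step 2
Reactants: 2 3-[4-(benzyloxy)phenyl]propan-1-ol
Product: 3 3-[4-(benzyloxy)phenyl]propanal
Conditions: TEMPO (10 mol %), PhI(OAc)2 (1.1 equiv), CH2Cl2, rt
Reagents that add atoms: none
Why: Oxoammonium (TEMPO) oxidation of a primary alcohol, which should stop at the aldehyde and leave the benzyl ether alone.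

Step 3
Reactants: 3 3-[4-(benzyloxy)phenyl]propanal; 4 allylboronic acid pinacol ester
Product: 6 (S)-1-[4-(benzyloxy)phenyl]hex-5-en-3-ol, via pinacol borate ester 5 (not isolated)
Conditions: (R)-3,3'-bis(2,4,6-triisopropylphenyl)-1,1'-binaphthyl-2,2'-diyl hydrogen phosphate [(R)-TRIP] (5 mol %), toluene, −30 °C; aq. NaHCO3 work-up
Reagents that add atoms: none
Why: Chiral phosphoric acid-catalysed allylboration through a closed chair transition state in which the acid activates the boronate oxygen; Re-face attack on 3 should set the carbinol as (S), the later C6. Any minor enantiomer becomes a separable diastereomer after step 8.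

Step 4
Reactants: 7 3,4-dihydroxy-5-methoxybenzaldehyde
Product: 8 3,4-bis(benzyloxy)-5-methoxybenzaldehyde
Conditions: BnBr (2.3 equiv), K2CO3, DMF, 60 °C
Reagents that add atoms: benzyl bromide, BrCc1ccccc1
Why: Double Williamson etherification of the catechol; the aldehyde is inert to carbonate base.

Step 5
Reactants: 8 3,4-bis(benzyloxy)-5-methoxybenzaldehyde; 9 triethyl phosphonoacetate
Product: 10 ethyl (E)-3-[3,4-bis(benzyloxy)-5-methoxyphenyl]prop-2-enoate
Conditions: NaH, THF, 0 °C to rt
Reagents that add atoms: none
Why: Horner–Wadsworth–Emmons olefination; the stabilised phosphonate anion should give the E enoate with an aromatic aldehyde.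

Step 6
Reactants: 10 ethyl (E)-3-[3,4-bis(benzyloxy)-5-methoxyphenyl]prop-2-enoate
Product: 11 (E)-3-[3,4-bis(benzyloxy)-5-methoxyphenyl]prop-2-en-1-ol
Conditions: i-Bu2AlH (2.2 equiv), CH2Cl2, −78 °C; aq. potassium sodium tartrate (KNaC4H4O6)
Reagents that add atoms: none
Why: 1,2-Reduction of an enoate by an aluminium hydride at low temperature should give the allylic alcohol without conjugate reduction.

Step 7
Reactants: 11 (E)-3-[3,4-bis(benzyloxy)-5-methoxyphenyl]prop-2-en-1-ol
Product: 12 tert-butyl (E)-3-[3,4-bis(benzyloxy)-5-methoxyphenyl]prop-2-en-1-yl carbonate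
Conditions: Boc2O (1.3 equiv), n-Bu4NHSO4 (5 mol %), 30% aq. NaOH, CH2Cl2, 0 °C
Reagents that add atoms: di-tert-butyl dicarbonate, CC(C)(C)OC(=O)OC(=O)OC(C)(C)C
Why: Phase-transfer O-acylation of a primary alcohol; the tert-butyl carbonate is chosen so that ionisation in step 8 releases only CO2 and hindered tert-butoxide.

Step 8
Reactants: 6 (S)-1-[4-(benzyloxy)phenyl]hex-5-en-3-ol; 12 tert-butyl (E)-3-[3,4-bis(benzyloxy)-5-methoxyphenyl]prop-2-en-1-yl carbonate
Product: 15 (3S)-1-[4-(benzyloxy)phenyl]hex-5-en-3-yl (1S)-1-[3,4-bis(benzyloxy)-5-methoxyphenyl]prop-2-en-1-yl ether, via lithium alkoxide 13 (not isolated), via copper alkoxide 14 (not isolated)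
Conditions: 6 (1.5 equiv), n-BuLi (1.5 equiv), THF, −78 to 0 °C; CuI (1.5 equiv), rt; then 12 (1.0 equiv), [Ir(cod)Cl]2 (2 mol %), (Sa,Sc,Sc)-O,O'-(1,1'-binaphthyl-2,2'-diyl) N,N-bis(1-phenylethyl)phosphoramidite (4 mol %), THF, 0 °C to rt; Et3N-washed silica
Reagents that add atoms: none
Why: Iridium-catalysed branch-selective allylic etherification: the cyclometallated iridium phosphoramidite complex ionises 12 to an η3-allyl species and the soft monovalent copper alkoxide 14 attacks the aryl-bearing terminus on the face away from the metal. The ligand should set C2 as (S) under catalyst control, the remote centre of 6 being carried unchanged; tert-butoxide is too hindered to compete as a nucleophile.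

Step 9
Reactants: 15 (3S)-1-[4-(benzyloxy)phenyl]hex-5-en-3-yl (1S)-1-[3,4-bis(benzyloxy)-5-methoxyphenyl]prop-2-en-1-yl ether
Product: 16 (2S,6S)-2-[3,4-bis(benzyloxy)-5-methoxyphenyl]-6-{2-[4-(benzyloxy)phenyl]ethyl}-3,6-dihydro-2H-pyran
Conditions: (H2IMes)(PCy3)Cl2Ru=CHPh (second-generation Grubbs catalyst, 3 mol %), CH2Cl2 (0.01 M), 40 °C, argon sweep
Reagents that add atoms: none
Why: Ring-closing olefin metathesis: the 14-electron ruthenium benzylidene formed by loss of PCy3 should load on the unhindered CH=CH2 of the allyl group on C6, add across the vinyl group on C2 in an intramolecular [2+2] step, and cyclorevert from the ruthenacyclobutane to form C3=C4 and a Ru=CH2 carrier, while ethene leaves the solution. The closest known reaction type is the closure of allyl homoallyl ethers to 3,6-dihydro-2H-pyrans with this catalyst. The ring is closed as a six-membered cyclic alkene from a 1,7-diene, the new double bond being endocyclic and therefore necessarily cis. No stereocentre is created; C2 (S) and C6 (S) are carried through because neither C–O bond nor the C2–H bond takes part. The selectivity needed is ring closure over intermolecular cross-metathesis and over double-bond migration: two monosubstituted alkenes, the folded conformation about the C–O–C linkage and high dilution should secure the first, and a short reaction time with fresh catalyst should limit ruthenium hydride formation and so the second. The benzyl and methyl ethers and the acid-sensitive C2–O1 bond are inert to the neutral catalyst.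

Step 10
Reactants: 16 (2S,6S)-2-[3,4-bis(benzyloxy)-5-methoxyphenyl]-6-{2-[4-(benzyloxy)phenyl]ethyl}-3,6-dihydro-2H-pyran
Product: 17 (2S,6S)-2-[3,4-bis(benzyloxy)-5-methoxyphenyl]-6-{2-[4-(benzyloxy)phenyl]ethyl}tetrahydro-4H-pyran-4-one
Conditions: PdCl2 (20 mol %), CuCl (1.0 equiv), O2 (1 atm), DMF–H2O (7:1), rt to 50 °C
Reagents that add atoms: water, O
Why: Tsuji–Wacker oxidation of a cyclic allylic ether: divalent palladium coordinates the alkene, and water should attack C4, the carbon remote from the inductively withdrawing C2–O1 bond, with palladium on C3. β-Hydride elimination and tautomerisation then give the 4-ketone; C2 and C6 are not involved.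

Step 11
Reactants: 17 (2S,6S)-2-[3,4-bis(benzyloxy)-5-methoxyphenyl]-6-{2-[4-(benzyloxy)phenyl]ethyl}tetrahydro-4H-pyran-4-one
Product: 18 (2S,4R,6S)-2-[3,4-bis(benzyloxy)-5-methoxyphenyl]-6-{2-[4-(benzyloxy)phenyl]ethyl}tetrahydro-2H-pyran-4-ol
Conditions: NaBH4, MeOH–CH2Cl2, −20 to 0 °C
Reagents that add atoms: none
Why: Hydride reduction of a conformationally locked ketone; axial attack on the chair with both C2 and C6 substituents equatorial should give the equatorial (4R) alcohol, cis to both.

Step 12
Reactants: 18 (2S,4R,6S)-2-[3,4-bis(benzyloxy)-5-methoxyphenyl]-6-{2-[4-(benzyloxy)phenyl]ethyl}tetrahydro-2H-pyran-4-ol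
Product: 19 (2S,4R,6S)-2-(3,4-dihydroxy-5-methoxyphenyl)-6-[2-(4-hydroxyphenyl)ethyl]tetrahydro-2H-pyran-4-ol
Conditions: H2 (1 atm), 10% Pd/C, EtOAc–MeOH, rt; filtration and concentration under argon
Reagents that add atoms: none
Why: Catalytic hydrogenolysis of three aryl benzyl ethers, which should be much faster than cleavage of the secondary dialkyl-type benzylic C2–O1 bond under neutral conditions. No stereocentre is touched.

## Compound list

1 | 3-(4-hydroxyphenyl)propan-1-ol | OCCCc1ccc(O)cc1 | starting material
2 | 3-[4-(benzyloxy)phenyl]propan-1-ol | OCCCc1ccc(OCc2ccccc2)cc1 | intermediate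
3 | 3-[4-(benzyloxy)phenyl]propanal | O=CCCc1ccc(OCc2ccccc2)cc1 | intermediate
4 | allylboronic acid pinacol ester | C=CCB1OC(C)(C)C(C)(C)O1 | starting material
5 | 2-{[(3S)-1-[4-(benzyloxy)phenyl]hex-5-en-3-yl]oxy}-4,4,5,5-tetramethyl-1,3,2-dioxaborolane | C=CC[C@@H](OB1OC(C)(C)C(C)(C)O1)CCc1ccc(OCc2ccccc2)cc1 | intermediate
6 | (S)-1-[4-(benzyloxy)phenyl]hex-5-en-3-ol | C=CC[C@@H](O)CCc1ccc(OCc2ccccc2)cc1 | intermediate
7 | 3,4-dihydroxy-5-methoxybenzaldehyde | COc1cc(C=O)cc(O)c1O | starting material
8 | 3,4-bis(benzyloxy)-5-methoxybenzaldehyde | COc1cc(C=O)cc(OCc2ccccc2)c1OCc1ccccc1 | intermediate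
9 | triethyl phosphonoacetate | CCOC(=O)CP(=O)(OCC)OCC | starting material
10 | ethyl (E)-3-[3,4-bis(benzyloxy)-5-methoxyphenyl]prop-2-enoate | CCOC(=O)/C=C/c1cc(OC)c(OCc2ccccc2)c(OCc2ccccc2)c1 | intermediate
11 | (E)-3-[3,4-bis(benzyloxy)-5-methoxyphenyl]prop-2-en-1-ol | OC/C=C/c1cc(OC)c(OCc2ccccc2)c(OCc2ccccc2)c1 | intermediate
12 | tert-butyl (E)-3-[3,4-bis(benzyloxy)-5-methoxyphenyl]prop-2-en-1-yl carbonate | CC(C)(C)OC(=O)OC/C=C/c1cc(OC)c(OCc2ccccc2)c(OCc2ccccc2)c1 | intermediate
13 | lithium (3S)-1-[4-(benzyloxy)phenyl]hex-5-en-3-olate | C=CC[C@@H]([O-])CCc1ccc(OCc2ccccc2)cc1.[Li+] | intermediate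
14 | copper (3S)-1-[4-(benzyloxy)phenyl]hex-5-en-3-olate (CuOR, monovalent copper) | C=CC[C@@H]([O-])CCc1ccc(OCc2ccccc2)cc1.[Cu+] | intermediate
15 | (3S)-1-[4-(benzyloxy)phenyl]hex-5-en-3-yl (1S)-1-[3,4-bis(benzyloxy)-5-methoxyphenyl]prop-2-en-1-yl ether | COc1cc([C@H](C=C)O[C@H](CC=C)CCc2ccc(OCc3ccccc3)cc2)cc(OCc2ccccc2)c1OCc1ccccc1 | intermediate
16 | (2S,6S)-2-[3,4-bis(benzyloxy)-5-methoxyphenyl]-6-{2-[4-(benzyloxy)phenyl]ethyl}-3,6-dihydro-2H-pyran | COc1cc([C@@H]2C=CC[C@H](CCc3ccc(OCc4ccccc4)cc3)O2)cc(OCc2ccccc2)c1OCc1ccccc1 | intermediate
17 | (2S,6S)-2-[3,4-bis(benzyloxy)-5-methoxyphenyl]-6-{2-[4-(benzyloxy)phenyl]ethyl}tetrahydro-4H-pyran-4-one | COc1cc([C@@H]2CC(=O)C[C@H](CCc3ccc(OCc4ccccc4)cc3)O2)cc(OCc2ccccc2)c1OCc1ccccc1 | intermediate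
18 | (2S,4R,6S)-2-[3,4-bis(benzyloxy)-5-methoxyphenyl]-6-{2-[4-(benzyloxy)phenyl]ethyl}tetrahydro-2H-pyran-4-ol | COc1cc([C@@H]2C[C@H](O)C[C@H](CCc3ccc(OCc4ccccc4)cc3)O2)cc(OCc2ccccc2)c1OCc1ccccc1 | intermediate
19 | (2S,4R,6S)-2-(3,4-dihydroxy-5-methoxyphenyl)-6-[2-(4-hydroxyphenyl)ethyl]tetrahydro-2H-pyran-4-ol | COc1cc([C@@H]2C[C@H](O)C[C@H](CCc3ccc(O)cc3)O2)cc(O)c1O | target

## Step count and least certain steps

Total: 12 steps. Longest linear sequence: 9 steps (7 → 8 → 10 → 11 → 12 → 15 → 16 → 17 → 18 → 19).

**Step 8 (allylic etherification).** The most likely failure is loss of branch selectivity and of diastereocontrol at C2. The branched ether is an allylic, benzylic ether of an oxygenated arene and can be re-ionised by the catalyst, which would leak material to the linear ether or to the C2 epimer. The hindered secondary alkoxide may also turn over slowly. The fallback gives up ether formation at C2–O1 and sets out from 6 and 8. Prins cyclisation in CF3CO2H–CH2Cl2 should proceed through the oxocarbenium ion in a chair with both substituents equatorial, trapped equatorially by trifluoroacetate, to give (2S,4R,6S)-2-[3,4-bis(benzyloxy)-5-methoxyphenyl]-6-{2-[4-(benzyloxy)phenyl]ethyl}tetrahydro-2H-pyran-4-yl trifluoroacetate F1. K2CO3 in MeOH would then bring the route back at 18, bypassing 15, 16 and 17.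

**Step 10 (Wacker oxidation).** Three things may go wrong: delivery of oxygen to C3 instead of C4, slow turnover on a 1,2-disubstituted cyclic alkene, and acid-promoted ionisation at C2 by the HCl the system generates. The fallback sets out from 16. Oxymercuration–demercuration (Hg(OAc)2, THF–H2O; then NaBH4, NaOH), in which water should again add at the carbon remote from the C2–O1 bond, would give (2S,6S)-2-[3,4-bis(benzyloxy)-5-methoxyphenyl]-6-{2-[4-(benzyloxy)phenyl]ethyl}tetrahydro-2H-pyran-4-ol F5 as a mixture of C4 epimers. Oxidation with Dess–Martin periodinane would then return to the route at 17.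

**Step 9 (key step, ring-closing metathesis).** The risk is low. What could go wrong is migration of a double bond by ruthenium hydride species before closure, or oligomerisation by cross-metathesis if the concentration is too high. A fallback without metathesis sets out from 6 and 8 and comes back at 17.
- Wacker oxidation of the terminal alkene of 6 (PdCl2, CuCl, O2, DMF–H2O) would give (4S)-6-[4-(benzyloxy)phenyl]-4-hydroxyhexan-2-one F2.
- Aldol addition of its alkoxide–enolate (LiN(i-Pr)2, 2.2 equiv, THF, −78 °C) to 8 would give (5S)-1-[3,4-bis(benzyloxy)-5-methoxyphenyl]-7-[4-(benzyloxy)phenyl]-1,5-dihydroxyheptan-3-one F3 as both C1 epimers.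
- A sulfonic acid resin in CH2Cl2 should dehydrate the benzylic carbinol to (1E,5S)-1-[3,4-bis(benzyloxy)-5-methoxyphenyl]-7-[4-(benzyloxy)phenyl]-5-hydroxyhept-1-en-3-one F4, formed in the flask, and close it by 6-endo oxa-Michael addition under thermodynamic control to the 2,6-cis ketone 17.

**Step 12 (hydrogenolysis).** The risk is over-reduction, that is, hydrogenolytic cleavage of the benzylic C2–O1 ring bond once the aryl ethers are gone, and oxidation of the free catechol during work-up in air. The fallback sets out from 18 and replaces reduction by Lewis acid dealkylation: BCl3 with pentamethylbenzene as benzyl cation scavenger, CH2Cl2, −78 °C, then MeOH, should give 19 directly. Any reversible ionisation at C2 under these conditions would re-close to the all-equatorial isomer. This fallback makes no compound outside the list (entry F0).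

## Further compounds

F1 | step 8 | (2S,4R,6S)-2-[3,4-bis(benzyloxy)-5-methoxyphenyl]-6-{2-[4-(benzyloxy)phenyl]ethyl}tetrahydro-2H-pyran-4-yl trifluoroacetate | COc1cc([C@@H]2C[C@H](OC(=O)C(F)(F)F)C[C@H](CCc3ccc(OCc4ccccc4)cc3)O2)cc(OCc2ccccc2)c1OCc1ccccc1
F2 | step 9 | (4S)-6-[4-(benzyloxy)phenyl]-4-hydroxyhexan-2-one | CC(=O)C[C@@H](O)CCc1ccc(OCc2ccccc2)cc1
F3 | step 9 | (5S)-1-[3,4-bis(benzyloxy)-5-methoxyphenyl]-7-[4-(benzyloxy)phenyl]-1,5-dihydroxyheptan-3-one (both C1 epimers) | COc1cc(C(O)CC(=O)C[C@@H](O)CCc2ccc(OCc3ccccc3)cc2)cc(OCc2ccccc2)c1OCc1ccccc1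
F4 | step 9 | (1E,5S)-1-[3,4-bis(benzyloxy)-5-methoxyphenyl]-7-[4-(benzyloxy)phenyl]-5-hydroxyhept-1-en-3-one | COc1cc(/C=C/C(=O)C[C@@H](O)CCc2ccc(OCc3ccccc3)cc2)cc(OCc2ccccc2)c1OCc1ccccc1
F5 | step 10 | (2S,6S)-2-[3,4-bis(benzyloxy)-5-methoxyphenyl]-6-{2-[4-(benzyloxy)phenyl]ethyl}tetrahydro-2H-pyran-4-ol (both C4 epimers) | COc1cc([C@@H]2CC(O)C[C@H](CCc3ccc(OCc4ccccc4)cc3)O2)cc(OCc2ccccc2)c1OCc1ccccc1
F0 | step 12 | none | none
A1 | alternative 1 | 2-{(2S)-2-[3,4-bis(benzyloxy)-5-methoxyphenyl]-2-hydroxyethyl}-2-{(2S)-4-[4-(benzyloxy)phenyl]-2-[(tert-butyldimethylsilyl)oxy]butyl}-1,3-dithiane | COc1cc([C@@H](O)CC2(SCCCS2)C[C@@H](O[Si](C)(C)C(C)(C)C)CCc2ccc(OCc3ccccc3)cc2)cc(OCc2ccccc2)c1OCc1ccccc1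
A2 | alternative 1 | (S)-2-{2-[4-(benzyloxy)phenyl]ethyl}oxirane | [C@H]1(CCc2ccc(OCc3ccccc3)cc2)CO1
A3 | alternative 1 | (R)-2-[3,4-bis(benzyloxy)-5-methoxyphenyl]oxirane | COc1cc([C@@H]2CO2)cc(OCc2ccccc2)c1OCc1ccccc1
A4 | alternative 1 | 2-(tert-butyldimethylsilyl)-1,3-dithiane | CC(C)(C)[Si](C)(C)C1SCCCS1
A5 | alternative 2 | (3S)-5-[4-(benzyloxy)phenyl]-3-hydroxypentanoic acid | OC(=O)C[C@@H](O)CCc1ccc(OCc2ccccc2)cc1
A6 | alternative 2 | (2S,6S)-2-[3,4-bis(benzyloxy)-5-methoxyphenyl]-6-{2-[4-(benzyloxy)phenyl]ethyl}-1,3-dioxan-4-one | O=C1C[C@H](CCc2ccc(OCc3ccccc3)cc2)O[C@H](c2cc(OC)c(OCc3ccccc3)c(OCc3ccccc3)c2)O1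
A7 | alternative 2 | (2S,6S)-2-[3,4-bis(benzyloxy)-5-methoxyphenyl]-6-{2-[4-(benzyloxy)phenyl]ethyl}-4-methylidene-1,3-dioxane | C=C1C[C@H](CCc2ccc(OCc3ccccc3)cc2)O[C@H](c2cc(OC)c(OCc3ccccc3)c(OCc3ccccc3)c2)O1
A8 | alternative 2 | (2S,6S)-2-[3,4-bis(benzyloxy)-5-methoxyphenyl]-6-{2-[4-(benzyloxy)phenyl]ethyl}tetrahydro-4H-pyran-4-one (identical with 17) | COc1cc([C@@H]2CC(=O)C[C@H](CCc3ccc(OCc4ccccc4)cc3)O2)cc(OCc2ccccc2)c1OCc1ccccc1
A9 | alternative 3 | (E)-1-[4-(benzyloxy)phenyl]-3-{(1S,3S)-1-[3,4-bis(benzyloxy)-5-methoxyphenyl]-3-[(tert-butyldimethylsilyl)oxy]-4-iodobutoxy}prop-2-en-1-one | COc1cc([C@H](C[C@@H](CI)O[Si](C)(C)C(C)(C)C)O/C=C/C(=O)c2ccc(OCc3ccccc3)cc2)cc(OCc2ccccc2)c1OCc1ccccc1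
A10 | alternative 3 | 1-[4-(benzyloxy)phenyl]-2-{(2R,4R,6S)-6-[3,4-bis(benzyloxy)-5-methoxyphenyl]-4-[(tert-butyldimethylsilyl)oxy]tetrahydro-2H-pyran-2-yl}ethan-1-one (all-cis) | COc1cc([C@@H]2C[C@H](O[Si](C)(C)C(C)(C)C)C[C@H](CC(=O)c3ccc(OCc4ccccc4)cc3)O2)cc(OCc2ccccc2)c1OCc1ccccc1
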